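Numbering: C1 is the methyl-bearing quaternary carbon, C4=C5 the tetrasubstituted alkene (C5 at the ring fusion), C6 and C7 the adjacent methylenes of the seven-membered ring, C8=C9 its trisubstituted alkene (C8 carries the ester CH2). The seven-membered ring is disconnected at C6–C7. With C5 as a ketone in place of the C4=C5 alkene, O=C5–C6–C7–C8=C9 is a γ,δ-unsaturated ketone, the Claisen retron. One thermal [3,3] shift of a racemic 2-methylidene-5-alkenyloxolane closes the cycloheptenone, forms C6–C7 and places the C8=C9 alkene with its CH2O group. A chiral-imine Michael addition then sets C1, and a McMurry coupling of the 1,5-diketone closes the cyclopentene.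

Key step: step 5

Assumption: the facial preference of the chiral-imine Michael addition on the seven-membered ketone is taken to be that established for 2-methylcyclohexanone imines, which calls for the (R)-amine to reach the R-configured quaternary carbon of the target.

Step 1
Reactants: 1 2-bromoprop-2-en-1-ol
Product: 2 [(2-bromoprop-2-en-1-yl)oxy](tert-butyl)diphenylsilane
Conditions: TBDPSCl, imidazole, CH2Cl2, 0 °C to rt
Reagents that add atoms: tert-butyl(chloro)diphenylsilane (TBDPSCl) CC(C)(C)[Si](Cl)(c1ccccc1)c1ccccc1
Why: Imidazole-promoted silylation of a primary alcohol is routine and gives a silyl ether robust enough to mask the future ester oxygen through the chromium, thermal and low-valent titanium steps; no stereocentre is involved.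

Step 2
Reactants: 3 ethyl 2-methylpent-4-enoate
Product: 4 ethyl 2-methyl-4-oxobutanoate
Conditions: O3, CH2Cl2, −78 °C; then Me2S, −78 °C to rt
Reagents that add atoms: ozone [O-][O+]=O
Why: Ozonolysis with reductive work-up cleaves the terminal alkene to the aldehyde without touching the ester; the α-stereocentre is racemic and may remain so.

Step 3
Reactants: 2 [(2-bromoprop-2-en-1-yl)oxy](tert-butyl)diphenylsilane, 4 ethyl 2-methyl-4-oxobutanoate
Product: 6 5-(3-{[tert-butyl(diphenyl)silyl]oxy}prop-1-en-2-yl)-3-methyloxolan-2-one, via hydroxy ester 5 (not isolated)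
Conditions: CrCl2, NiCl2 (cat.), DMF, rt; then PPTS (cat.), PhMe, 60 °C
Reagents that add atoms: none
Why: Nozaki–Hiyama–Kishi coupling, in which zerovalent nickel activates the alkenyl bromide and passes the alkenyl group to trivalent chromium, should add to the aldehyde but not to the ester, and the γ-hydroxy ester then lactonises under mild acid; the new carbinol centre is formed without control, which is harmless because it is destroyed in step 5.

Step 4
Reactants: 6 5-(3-{[tert-butyl(diphenyl)silyl]oxy}prop-1-en-2-yl)-3-methyloxolan-2-one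
Product: 7 tert-butyl{[2-(4-methyl-5-methylideneoxolan-2-yl)prop-2-en-1-yl]oxy}diphenylsilane
Conditions: Cp2TiMe2, PhMe, 75 °C, dark; filtration through basic alumina
Reagents that add atoms: dimethyltitanocene (Cp2TiMe2) C[Ti](C)(C1C=CC=C1)C1C=CC=C1
Why: Petasis methylenation, in which titanocene methylidene (formed by loss of methane) undergoes [2+2] addition and cycloreversion with the lactone carbonyl, should give the exocyclic enol ether under non-basic conditions that leave the silyl ether alone; no new stereocentre is formed.

Step 5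
Reactants: 7 tert-butyl{[2-(4-methyl-5-methylideneoxolan-2-yl)prop-2-en-1-yl]oxy}diphenylsilane
Product: 8 5-({[tert-butyl(diphenyl)silyl]oxy}methyl)-2-methylcyclohept-4-en-1-one
Conditions: PhMe, Et3N (trace), base-washed sealed tube, 180 °C
Reagents that add atoms: none
Why: This is a concerted thermal [3,3]-sigmatropic (Claisen) rearrangement of the allyl vinyl ether array C6=C5–O–C9–C8=C7 through the boat-like six-membered transition state that the oxolane enforces: the methylidene carbon C6 bonds to the terminal alkene carbon C7 while the ring O–C9 bond breaks, giving the C5 ketone and the C8=C9 ring alkene. The closest known reaction type is the Claisen ring expansion of 2-methylidene-5-vinyloxolanes to cyclohept-4-enones. The seven-membered carbocycle is closed as a sigmatropic two-carbon enlargement of the five-membered ether (not an exo or endo attack), and the tether allows only the cis ring alkene. No stereocentre is created: the carbinol carbon C9 becomes sp2 and the methyl-bearing carbon stays racemic, so both diastereomers of 7 should converge on 8. Regiochemistry is fixed because only one [3,3] array exists; the selectivity needed is against migration of the exocyclic enol ether double bond into the ring, which the acid-free, amine-buffered medium is meant to secure.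

Step 6
Reactants: 8 5-({[tert-butyl(diphenyl)silyl]oxy}methyl)-2-methylcyclohept-4-en-1-one, 9 (1R)-1-phenylethan-1-amine, 10 4-methylpent-1-en-3-one
Product: 13 (2R)-5-({[tert-butyl(diphenyl)silyl]oxy}methyl)-2-methyl-2-(4-methyl-3-oxopentyl)cyclohept-4-en-1-one, via ketimine 11 (not isolated), via Michael adduct ketimine 12 (not isolated)
Conditions: 9, PhMe, 4 Å MS, reflux; then 10, THF, 40 °C; then 20% aq AcOH, rt
Reagents that add atoms: water O
Why: In this asymmetric Michael addition of a chiral ketimine, 11 should react through its more substituted secondary enamine tautomer (so racemic 8 converges) in an aza-ene-like transition state with the vinyl ketone delivered to the enamine face away from the phenyl group, which sets the quaternary carbon as R, and aqueous acid then hydrolyses 12 to the ketone and releases the amine.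

Step 7
Reactants: 13 (2R)-5-({[tert-butyl(diphenyl)silyl]oxy}methyl)-2-methyl-2-(4-methyl-3-oxopentyl)cyclohept-4-en-1-one
Product: 14 tert-butyl{[(8aR)-8a-methyl-3-(propan-2-yl)-1,2,4,5,8,8a-hexahydroazulen-6-yl]methoxy}diphenylsilane
Conditions: TiCl3(DME)1.5, Zn–Cu, DME, reflux, slow addition of 13
Reagents that add atoms: none
Why: In this McMurry coupling, zerovalent titanium should join the two ketones of the 1,5-diketone to a titanium pinacolate and deoxygenate it to the tetrasubstituted cyclopentene alkene, a favourable ring size for the reaction; the quaternary centre has no α-hydrogen and cannot be scrambled.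

Step 8
Reactants: 14 tert-butyl{[(8aR)-8a-methyl-3-(propan-2-yl)-1,2,4,5,8,8a-hexahydroazulen-6-yl]methoxy}diphenylsilane
Product: 15 [(8aR)-8a-methyl-3-(propan-2-yl)-1,2,4,5,8,8a-hexahydroazulen-6-yl]methanol
Conditions: TBAF, THF, 0 °C to rt
Reagents that add atoms: none
Why: Fluoride-driven desilylation should free the primary allylic alcohol without affecting either alkene; the stereocentre is not involved.

Step 9
Reactants: 15 [(8aR)-8a-methyl-3-(propan-2-yl)-1,2,4,5,8,8a-hexahydroazulen-6-yl]methanol, 16 4-hydroxy-3-methoxybenzoic acid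
Product: 17 [(8aR)-8a-methyl-3-(propan-2-yl)-1,2,4,5,8,8a-hexahydroazulen-6-yl]methyl 4-hydroxy-3-methoxybenzoate
Conditions: PPh3, DIAD, THF, 0 °C to rt
Reagents that add atoms: none
Why: In this Mitsunobu esterification the alcohol is activated as an alkoxyphosphonium ion and displaced at the unhindered primary allylic carbon by the carboxylate of 16, whose carboxylic acid is far more acidic than its phenol and should therefore react selectively without protection; the remote quaternary centre is unchanged.

Compound list
1 | 2-bromoprop-2-en-1-ol | OCC(Br)=C | starting material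
2 | [(2-bromoprop-2-en-1-yl)oxy](tert-butyl)diphenylsilane | C=C(Br)CO[Si](c1ccccc1)(c1ccccc1)C(C)(C)C | intermediate
3 | ethyl 2-methylpent-4-enoate (racemic) | CCOC(=O)C(C)CC=C | starting material
4 | ethyl 2-methyl-4-oxobutanoate (racemic) | CCOC(=O)C(C)CC=O | intermediate
5 | ethyl 6-{[tert-butyl(diphenyl)silyl]oxy}-4-hydroxy-2-methyl-5-methylidenehexanoate (mixture of diastereomers, not isolated) | CCOC(=O)C(C)CC(O)C(=C)CO[Si](c1ccccc1)(c1ccccc1)C(C)(C)C | intermediate
6 | 5-(3-{[tert-butyl(diphenyl)silyl]oxy}prop-1-en-2-yl)-3-methyloxolan-2-one (racemic, mixture of diastereomers) | CC1CC(C(=C)CO[Si](c2ccccc2)(c2ccccc2)C(C)(C)C)OC1=O | intermediate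
7 | tert-butyl{[2-(4-methyl-5-methylideneoxolan-2-yl)prop-2-en-1-yl]oxy}diphenylsilane (racemic, mixture of diastereomers) | C=C1OC(C(=C)CO[Si](c2ccccc2)(c2ccccc2)C(C)(C)C)CC1C | intermediate
8 | 5-({[tert-butyl(diphenyl)silyl]oxy}methyl)-2-methylcyclohept-4-en-1-one (racemic) | CC1CC=C(CO[Si](c2ccccc2)(c2ccccc2)C(C)(C)C)CCC1=O | intermediate
9 | (1R)-1-phenylethan-1-amine | C[C@@H](N)c1ccccc1 | starting material
10 | 4-methylpent-1-en-3-one (isopropyl vinyl ketone) | C=CC(=O)C(C)C | starting material
11 | 5-({[tert-butyl(diphenyl)silyl]oxy}methyl)-2-methyl-N-[(1R)-1-phenylethyl]cyclohept-4-en-1-imine (epimers at C2, in equilibrium with the secondary enamine, not isolated) | C[C@@H](N=C1CCC(CO[Si](c2ccccc2)(c2ccccc2)C(C)(C)C)=CCC1C)c1ccccc1 | intermediate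
12 | (2R)-5-({[tert-butyl(diphenyl)silyl]oxy}methyl)-2-methyl-2-(4-methyl-3-oxopentyl)-N-[(1R)-1-phenylethyl]cyclohept-4-en-1-imine (not isolated) | C[C@@H](N=C1CCC(CO[Si](c2ccccc2)(c2ccccc2)C(C)(C)C)=CC[C@@]1(C)CCC(=O)C(C)C)c1ccccc1 | intermediate
13 | (2R)-5-({[tert-butyl(diphenyl)silyl]oxy}methyl)-2-methyl-2-(4-methyl-3-oxopentyl)cyclohept-4-en-1-one | O=C1CCC(CO[Si](c2ccccc2)(c2ccccc2)C(C)(C)C)=CC[C@@]1(C)CCC(=O)C(C)C | intermediate
14 | tert-butyl{[(8aR)-8a-methyl-3-(propan-2-yl)-1,2,4,5,8,8a-hexahydroazulen-6-yl]methoxy}diphenylsilane | CC(C)C1=C2CCC(CO[Si](c3ccccc3)(c3ccccc3)C(C)(C)C)=CC[C@@]2(C)CC1 | intermediate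
15 | [(8aR)-8a-methyl-3-(propan-2-yl)-1,2,4,5,8,8a-hexahydroazulen-6-yl]methanol | CC(C)C1=C2CCC(CO)=CC[C@@]2(C)CC1 | intermediate
16 | 4-hydroxy-3-methoxybenzoic acid (vanillic acid) | COc1cc(C(=O)O)ccc1O | starting material
17 | [(8aR)-8a-methyl-3-(propan-2-yl)-1,2,4,5,8,8a-hexahydroazulen-6-yl]methyl 4-hydroxy-3-methoxybenzoate | COc1cc(C(=O)OCC2=CC[C@@]3(C)CCC(C(C)C)=C3CC2)ccc1O | target

Total step count: 9. Longest linear sequence: 8 steps (steps 2 to 9, from 3 to 17).

Steps most likely to fail

Step 5. The exocyclic enol ether may isomerise to the endocyclic 2,3-dimethyl-4,5-dihydrofuran (or hydrolyse) under traces of acid or titanium residues before the [3,3] shift, which removes the vinyl ether terminus. The fallback sets out from lactone 6 and comes back at ketone 8. One equivalent of MeLi (THF, −78 °C) adds once to 6 to give the methyl hemiketal 5-(3-{[tert-butyl(diphenyl)silyl]oxy}prop-1-en-2-yl)-2,3-dimethyloxolan-2-ol F1. Heating the hemiketal in xylene at 150 °C with a catalytic weak acid (pivalic acid) and removal of water dehydrates it reversibly. Exocyclic and endocyclic enol ethers then interconvert through the oxocarbenium ion, and the irreversible [3,3] shift of the exocyclic isomer 7, formed in the flask, should drain the equilibrium to 8. The double-bond migration thus becomes a harmless pre-equilibrium.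

Step 6. Alkylation may proceed through the less substituted enamine at the ring methylene, facial discrimination on the flexible seven-membered enamine may be poor, and the vinyl ketone may polymerise. The fallback sets out from ketone 8 and comes back at diketone 13 by a palladium-catalysed decarboxylative asymmetric allylic alkylation. TMSCl, NaI and Et3N in MeCN convert 8 into the more substituted silyl enol ether F2, and MeLi followed by allyl chloroformate turns it into the allyl enol carbonate F3. Pd2(dba)3 with (S)-t-BuPHOX in THF should ionise the carbonate, expel CO2 and recombine enolate and allyl fragment under ligand control to the (R)-allyl ketone F4. Hydroboration of its terminal alkene with 9-BBN and oxidation with NaBO3 gives the primary alcohol F5, and Dess–Martin periodinane gives the aldehyde F6. i-PrMgBr at −78 °C should add to the aldehyde in preference to the hindered ketone to give the ketol F7, and a second Dess–Martin oxidation gives 13.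

Step 7. The coupling may stop at the titanium pinacolate, the hindered ketones may simply be reduced, and the allylic silyl ether may be lost under the long Lewis-acidic reflux. The fallback sets out from diketone 13 and comes back at diene 14. SmI2 (THF, t-BuOH, −78 °C to rt) should close the 1,5-diketone by pinacol coupling to the cis-diol F8. Thiocarbonyldiimidazole (DMAP, PhMe, reflux) converts it into the cyclic thionocarbonate F9, and Corey–Winter fragmentation with P(OMe)3 at 110 °C should deliver the tetrasubstituted alkene of 14.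

Further compounds
F1 | step 5 | 5-(3-{[tert-butyl(diphenyl)silyl]oxy}prop-1-en-2-yl)-2,3-dimethyloxolan-2-ol | CC1CC(C(=C)CO[Si](c2ccccc2)(c2ccccc2)C(C)(C)C)OC1(C)O
F2 | step 6 | tert-butyl({4-methyl-5-[(trimethylsilyl)oxy]cyclohepta-1,4-dien-1-yl}methoxy)diphenylsilane | C[Si](C)(C)OC1=C(C)CC=C(CO[Si](c2ccccc2)(c2ccccc2)C(C)(C)C)CC1
F3 | step 6 | 5-({[tert-butyl(diphenyl)silyl]oxy}methyl)-2-methylcyclohepta-1,4-dien-1-yl prop-2-en-1-yl carbonate | C=CCOC(=O)OC1=C(C)CC=C(CO[Si](c2ccccc2)(c2ccccc2)C(C)(C)C)CC1
F4 | step 6 | (2R)-5-({[tert-butyl(diphenyl)silyl]oxy}methyl)-2-methyl-2-(prop-2-en-1-yl)cyclohept-4-en-1-one | O=C1CCC(CO[Si](c2ccccc2)(c2ccccc2)C(C)(C)C)=CC[C@@]1(C)CC=C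
F5 | step 6 | (2R)-5-({[tert-butyl(diphenyl)silyl]oxy}methyl)-2-(3-hydroxypropyl)-2-methylcyclohept-4-en-1-one | O=C1CCC(CO[Si](c2ccccc2)(c2ccccc2)C(C)(C)C)=CC[C@@]1(C)CCCO
F6 | step 6 | (2R)-5-({[tert-butyl(diphenyl)silyl]oxy}methyl)-2-methyl-2-(3-oxopropyl)cyclohept-4-en-1-one | O=C1CCC(CO[Si](c2ccccc2)(c2ccccc2)C(C)(C)C)=CC[C@@]1(C)CCC=O
F7 | step 6 | (2R)-5-({[tert-butyl(diphenyl)silyl]oxy}methyl)-2-(3-hydroxy-4-methylpentyl)-2-methylcyclohept-4-en-1-one (carbinol epimers) | O=C1CCC(CO[Si](c2ccccc2)(c2ccccc2)C(C)(C)C)=CC[C@@]1(C)CCC(O)C(C)C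
F8 | step 7 | (8aR)-6-({[tert-butyl(diphenyl)silyl]oxy}methyl)-8a-methyl-3-(propan-2-yl)-1,2,3,3a,4,5,8,8a-octahydroazulene-3,3a-diol (cis-diol) | CC(C)C1(O)C2(O)CCC(CO[Si](c3ccccc3)(c3ccccc3)C(C)(C)C)=CC[C@@]2(C)CC1
F9 | step 7 | cyclic thionocarbonate of the cis-diol, (8aR)-configured | CC(C)C12OC(=S)OC13CCC(CO[Si](c4ccccc4)(c4ccccc4)C(C)(C)C)=CC[C@@]3(C)CC2
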